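**Handover.** Beta, neighbour to the other flasks, is the plain case: everything goes in together at 20 °C. The others change how first end groups enter, or start cold.

all flasks: second end groups 0.220 M; time 80 min
- zeta: first end groups 0.22 M (fed, over 30 min); temperature 20 °C; all else is in the flask from the start; the feed brings no volume worth counting
- epsilon: first end groups 0.22 M (fed, over 30 min); the addition at −20 °C, then warmed to 20 °C; the feed brings no volume worth counting
- eta: first end groups 0.22 M; everything together at the start at −20 °C, warmed to 20 °C at 30 min
- beta: first end groups 0.22 M; temperature 20 °C; everything together at the start
- delta: first end groups 0.22 M (in portions, 3, over 30 min); temperature 20 °C; first portion at the start, last at 30 min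

    first end groups + second end groups → links (k1 = 0.44 M⁻¹ s⁻¹, Ea1 = 37.0 kJ mol⁻¹)
    first end groups + second end groups → rings, rate k2*[first end groups] as long as [second end groups] is above zero (k2 = 0.0031 s⁻¹, Ea2 = 92.0 kJ mol⁻¹)
    first end groups ⇌ dormant form (K3 = 14, k3 = 1.9 × 10⁻⁴ s⁻¹, Ea3 = 96.0 kJ mol⁻¹, ΔH3 = −35.0 kJ mol⁻¹)
    first end groups → decomposition product (k4 = 6.0 × 10⁻⁷ s⁻¹, Ea4 = 98.0 kJ mol⁻¹)
    first end groups + links → side product (k5 = 0.0015 M⁻¹ s⁻¹, Ea5 = 69.0 kJ mol⁻¹)
    (constants at 20 °C)

- percent here means first end groups units held: one side product counts as two
- all constants are for 20 °C and move with temperature by the activation energies and enthalpies

* the flask with the highest amount of links, in percent of the first end groups charged ("all alike" if they lie within 1.5 percentage points) (zeta / epsilon / eta / beta / delta / all alike)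
* final links, as a percentage of the first end groups charged, in zeta
* final links, as a percentage of the first end groups charged, in epsilon
* final links, as a percentage of the first end groups charged, in eta
* final links, as a percentage of the first end groups charged, in beta
* final links, as a percentage of the first end groups charged, in delta

**Ring threshold.** Links and rings both consume first end groups, so these cancel from the ratio of the two rates. Ring constant over link constant gives 0.00705 M; this ring threshold, the concentration of second end groups at which links and rings form equally fast, is the effective molarity. A second end group lost becomes a ring with the share threshold/(threshold + second end groups). Integrated at one fixed temperature, rings = threshold × ln[(start + threshold)/(end + threshold)], with start and end the second end groups. The feed does not appear in this expression.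

**Expected at return.** At 20 °C, with second end groups run down to nil, rings come to 0.0245 M, or 11.1% of the charge. That leaves about 88.9% links in zeta, beta and delta, before side product. Cold, the threshold falls to 1.99 × 10⁻⁴ M, far below the warm value. In eta, equal charges reacting at the cold link constant 0.0400 M⁻¹ s⁻¹ give by reckoning 0.0131 M of second end groups at warming. Applying the rule cold and then warm gives 0.00795 M rings, so about 96.4% links. Epsilon stays open, since its second end groups at warming are not reckoned here.

**Not to touch.** Eta stays cold until 30.0 min, because the cold threshold lies far below the warm one.

**The forecast.** It names eta, with 87.8% for zeta, 93% for epsilon, 95.9% for eta, 87.8% for beta and 87.8% for delta, since cooling “suppresses the high-activation-energy ring closure far more than link formation”. The hand figure for zeta stands higher than the forecast's.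

**The result.** Links are highest in eta: 96.0%, against 92.9% in epsilon and 88.0%, 88.0% and 88.0% in zeta, beta and delta. The forecast names the right flask, and its figures lie within the tolerance.

**Eta's timing.** At 1.77 min, eta made links 570 times as fast as rings, which by the cold threshold reads as 0.114 M of second end groups standing. By 8.00 min, eta had 84% of its link turnover up to 80.0 min behind it but 4.8% of its ring turnover, and the ring turnover reached its midpoint at 31.8 min, later than the warming.

**Second flask.** Eta's neighbour with 0.13 M of second end groups has first end groups in excess. Taking second end groups as used up cold, the cold threshold gives rings of 0.587% of the first end groups charged. That neighbour ends with 0.578% rings, 45.6% links and 25.7% side product, and its second end groups stand at 0% of their own charge.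

(The numbers of this flask were chosen freely; no experiment stands behind them.)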